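**Plan**

- Rings: coumarin benzo ring A, pyranone ring B, chroman benzene ring C, dihydropyran ring D. The C3=C4 double bond lies in the six-membered lactone ring B, whose O1–C2 ester bond can be made first, so the retrosynthesis cuts C3=C4 (olefin metathesis) and then O1–C2 (esterification).
- Ring A half: a 2-vinylphenol whose vinyl CH2 is cut back to the formyl group of 2,4-dihydroxy-6-methoxybenzaldehyde. The C7 oxygen is carried as a triisopropylsilyl ether, chosen over a smaller silyl group because it must outlast a phenoxide-forming Wittig step.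
- Ring C/D half: a 2-arylacrylic acid, cut at the C=CH2 bond (formaldehyde), at the aryl–CH2 bond (1,2-aryl shift of an acetophenone) and at the C–C and C–O bonds of ring D (3-methylbut-2-enal onto 2,4-dihydroxyacetophenone).
- Forward order: ring D closes first and is saturated, the acrylic acid side chain is built, the ester joins the halves, ring B closes last by metathesis, and desilylation ends the route.
- Stereochemistry: the target has no stereocentre; its only geometric element, the C3=C4 alkene, is cis because it is endocyclic.

Key step: step 10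

**Route**

Step 1
Reactants: 1 2,4-dihydroxyacetophenone; 2 3-methylbut-2-enal
Product: 4 1-(5-hydroxy-2,2-dimethyl-2H-chromen-6-yl)ethanone, via ortho-quinone methide 3 (not isolated)
Conditions: pyridine, 140 °C, sealed tube
Reagents that add atoms: none
Why: Pyridine-mediated chromenylation of a resorcinol: aldol-type attack of C3 (between the two oxygens) on the enal and loss of water should give quinone methide 3, which closes by oxa-6π electrocyclisation through the 4-oxygen because the 2-hydroxyl stays hydrogen-bonded to the acetyl group.

Step 2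
Reactants: 4 1-(5-hydroxy-2,2-dimethyl-2H-chromen-6-yl)ethanone
Product: 5 1-(5-hydroxy-2,2-dimethylchroman-6-yl)ethanone
Conditions: H2 (1 atm), 10% Pd/C, EtOAc, rt
Reagents that add atoms: none
Why: Catalytic hydrogenation of the styrene-type C3=C4 bond of a 2,2-dimethylchromene is fast at atmospheric pressure, while the chelated aryl ketone should be untouched if the reaction is stopped at one equivalent of hydrogen.

Step 3
Reactants: 5 1-(5-hydroxy-2,2-dimethylchroman-6-yl)ethanone
Product: 6 1-(5-methoxy-2,2-dimethylchroman-6-yl)ethanone
Conditions: MeI, K2CO3, DMF, 40 °C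
Reagents that add atoms: iodomethane, CI
Why: Williamson O-methylation; the chelated phenol is slow to react, so a polar aprotic solvent and gentle warming are used.

Step 4
Reactants: 6 1-(5-methoxy-2,2-dimethylchroman-6-yl)ethanone
Product: 7 methyl 2-(5-methoxy-2,2-dimethylchroman-6-yl)acetate
Conditions: Tl(NO3)3·3H2O, MeOH, cat. HClO4, rt
Reagents that add atoms: methanol, CO
Why: Thallium trinitrate oxidative rearrangement of an aryl methyl ketone: oxythallation of the enol form by trivalent thallium is followed by a 1,2-shift of the electron-rich aryl group with loss of monovalent thallium, a reaction that works best on alkoxy-substituted acetophenones.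

Step 5
Reactants: 7 methyl 2-(5-methoxy-2,2-dimethylchroman-6-yl)acetate
Product: 9 methyl 2-(5-methoxy-2,2-dimethylchroman-6-yl)acrylate, via hydroxymethyl aldol adduct 8 (not isolated)
Conditions: (CH2O)n, K2CO3, Bu4NI (cat.), toluene, 80 °C
Reagents that add atoms: paraformaldehyde (as formaldehyde), C=O
Why: Aldol addition of the arylacetate enolate to formaldehyde followed by E1cB loss of water is the standard methylenation of arylacetates to 2-arylacrylates; the product has no α-hydrogen and cannot react a second time.

Step 6
Reactants: 9 methyl 2-(5-methoxy-2,2-dimethylchroman-6-yl)acrylate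
Product: 10 2-(5-methoxy-2,2-dimethylchroman-6-yl)acrylic acid
Conditions: LiOH·H2O, THF/H2O, 0 °C to rt; then 1 M HCl to pH 3, cold work-up
Reagents that add atoms: lithium hydroxide, [Li+].[OH-]
Why: Ester saponification by acyl–oxygen cleavage; low temperature and prompt use of the acid limit conjugate addition and self-condensation of the 2-arylacrylic acid.

Step 7
Reactants: 11 2,4-dihydroxy-6-methoxybenzaldehyde
Product: 12 2-hydroxy-6-methoxy-4-[(triisopropylsilyl)oxy]benzaldehyde
Conditions: TIPSCl (1.05 equiv), imidazole, CH2Cl2, 0 °C
Reagents that add atoms: triisopropylsilyl chloride, CC(C)[Si](Cl)(C(C)C)C(C)C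
Why: Selective silylation of the para-hydroxyl, which is the more acidic and accessible one, while the ortho-hydroxyl is held in a hydrogen bond to the formyl group.

Step 8
Reactants: 12 2-hydroxy-6-methoxy-4-[(triisopropylsilyl)oxy]benzaldehyde
Product: 13 3-methoxy-5-[(triisopropylsilyl)oxy]-2-vinylphenol
Conditions: Ph3PCH3Br (2.5 equiv), KOtBu (2.4 equiv), THF, 0 °C to rt; sat. NH4Cl quench, neutral work-up, used at once
Reagents that add atoms: methyltriphenylphosphonium bromide, C[P+](c1ccccc1)(c1ccccc1)c1ccccc1.[Br-]
Why: Wittig methylenation of a salicylaldehyde with excess ylide, one equivalent being consumed by the phenol; the bulky silyl ether should resist the basic medium and silyl transfer to the phenoxide.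

Step 9
Reactants: 10 2-(5-methoxy-2,2-dimethylchroman-6-yl)acrylic acid; 13 3-methoxy-5-[(triisopropylsilyl)oxy]-2-vinylphenol
Product: 14 3-methoxy-5-[(triisopropylsilyl)oxy]-2-vinylphenyl 2-(5-methoxy-2,2-dimethylchroman-6-yl)acrylate
Conditions: DIC, DMAP (0.2 equiv), CH2Cl2, 0 °C to rt
Reagents that add atoms: none
Why: Steglich esterification; carbodiimide activation with acyl transfer through the acylpyridinium joins the hindered acrylic acid and the phenol without acid or heat, which suits the acid-sensitive electron-rich styrene.

Step 10
Reactants: 14 3-methoxy-5-[(triisopropylsilyl)oxy]-2-vinylphenyl 2-(5-methoxy-2,2-dimethylchroman-6-yl)acrylate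
Product: 15 5-methoxy-3-(5-methoxy-2,2-dimethylchroman-6-yl)-7-[(triisopropylsilyl)oxy]-2H-chromen-2-one
Conditions: second-generation Grubbs catalyst (H2IMes)(PCy3)Cl2Ru=CHPh (5–10 mol%), toluene (5 mM), 80 °C, argon sparge
Reagents that add atoms: none
Why: The benzylidene of the catalyst exchanges onto the terminal styrene CH=CH2 of 14 (the 1,1-disubstituted, electron-poor arylacrylate does not initiate), the new ruthenium carbene adds intramolecularly to the acrylate C=CH2 in a [2+2] cycloaddition, and cycloreversion of the ruthenacyclobutane releases the coumarin and a ruthenium methylidene that carries the cycle with loss of ethylene. The closest known reaction type is the ring-closing metathesis of 2-vinylphenyl acrylates and methacrylates to coumarins, and of 2-arylacrylate esters to 3-aryl unsaturated lactones, with ruthenium N-heterocyclic carbene catalysts. Ring B, the six-membered pyranone, closes by formation of the C3=C4 bond between the two terminal alkenes, the O1–C2 ester bond being already in place. No stereocentre is formed, and the new alkene can only be cis because it is endocyclic in a six-membered ring. The step needs ring closure to win over intermolecular cross-metathesis of the styrene; the ortho placement of both alkenes on ring A, heating to populate the reactive ester rotamer, high dilution and removal of ethylene should secure this. The trisubstituted conjugated product alkene is inert to further metathesis, and the silyl ether, the methyl ethers and the chroman are spectators.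

Step 11
Reactants: 15 5-methoxy-3-(5-methoxy-2,2-dimethylchroman-6-yl)-7-[(triisopropylsilyl)oxy]-2H-chromen-2-one
Product: 16 7-hydroxy-5-methoxy-3-(5-methoxy-2,2-dimethylchroman-6-yl)-2H-chromen-2-one (CNP0139207.0)
Conditions: TBAF, AcOH (1:1), THF, 0 °C
Reagents that add atoms: none
Why: Fluoride cleavage of an aryl silyl ether; buffering with acetic acid keeps the medium from opening the lactone and protonates the phenoxide as it forms.

**Compound list**

1 | 2,4-dihydroxyacetophenone | CC(=O)c1ccc(O)cc1O | starting material
2 | 3-methylbut-2-enal | CC(C)=CC=O | starting material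
3 | 4-acetyl-3-hydroxy-2-(3-methylbut-2-enylidene)cyclohexa-3,5-dien-1-one (ortho-quinone methide) | CC(=O)C1=C(O)C(=CC=C(C)C)C(=O)C=C1 | intermediate (not isolated)
4 | 1-(5-hydroxy-2,2-dimethyl-2H-chromen-6-yl)ethanone | CC(=O)c1ccc2OC(C)(C)C=Cc2c1O | intermediate
5 | 1-(5-hydroxy-2,2-dimethylchroman-6-yl)ethanone | CC(=O)c1ccc2OC(C)(C)CCc2c1O | intermediate
6 | 1-(5-methoxy-2,2-dimethylchroman-6-yl)ethanone | COc1c(C(C)=O)ccc2OC(C)(C)CCc12 | intermediate
7 | methyl 2-(5-methoxy-2,2-dimethylchroman-6-yl)acetate | COC(=O)Cc1ccc2OC(C)(C)CCc2c1OC | intermediate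
8 | methyl 3-hydroxy-2-(5-methoxy-2,2-dimethylchroman-6-yl)propanoate (racemic) | COC(=O)C(CO)c1ccc2OC(C)(C)CCc2c1OC | intermediate (not isolated)
9 | methyl 2-(5-methoxy-2,2-dimethylchroman-6-yl)acrylate | COC(=O)C(=C)c1ccc2OC(C)(C)CCc2c1OC | intermediate
10 | 2-(5-methoxy-2,2-dimethylchroman-6-yl)acrylic acid | OC(=O)C(=C)c1ccc2OC(C)(C)CCc2c1OC | intermediate
11 | 2,4-dihydroxy-6-methoxybenzaldehyde | COc1cc(O)cc(O)c1C=O | starting material
12 | 2-hydroxy-6-methoxy-4-[(triisopropylsilyl)oxy]benzaldehyde | COc1cc(O[Si](C(C)C)(C(C)C)C(C)C)cc(O)c1C=O | intermediate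
13 | 3-methoxy-5-[(triisopropylsilyl)oxy]-2-vinylphenol | C=Cc1c(OC)cc(O[Si](C(C)C)(C(C)C)C(C)C)cc1O | intermediate
14 | 3-methoxy-5-[(triisopropylsilyl)oxy]-2-vinylphenyl 2-(5-methoxy-2,2-dimethylchroman-6-yl)acrylate | C=Cc1c(OC)cc(O[Si](C(C)C)(C(C)C)C(C)C)cc1OC(=O)C(=C)c1ccc2OC(C)(C)CCc2c1OC | intermediate
15 | 5-methoxy-3-(5-methoxy-2,2-dimethylchroman-6-yl)-7-[(triisopropylsilyl)oxy]-2H-chromen-2-one | O=c1oc2cc(O[Si](C(C)C)(C(C)C)C(C)C)cc(OC)c2cc1-c1ccc2OC(C)(C)CCc2c1OC | intermediate
16 | 7-hydroxy-5-methoxy-3-(5-methoxy-2,2-dimethylchroman-6-yl)-2H-chromen-2-one (CNP0139207.0) | COc1c(-c2cc3c(OC)cc(O)cc3oc2=O)ccc2c1CCC(C)(C)O2 | target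

**Step count**

Total step count: 11.
Longest linear sequence: 9 steps (steps 1 to 6, then 9, 10 and 11).

**Steps most likely to fail**

Step 10. Loading of ruthenium onto the doubly ortho-substituted styrene may be slow, and the carbene may be held in a chelate by the flanking methoxy or ester oxygen. Intermolecular cross-metathesis and catalyst decay could then outrun ring closure. The fallback sets out from 7 and 12 and forms the C3=C4 bond by condensation instead of metathesis. Saponification of 7 (LiOH, THF/H2O) should give 2-(5-methoxy-2,2-dimethylchroman-6-yl)acetic acid F1. Carbodiimide coupling of F1 with salicylaldehyde 12 (DIC, DMAP, CH2Cl2) should give 2-formyl-3-methoxy-5-[(triisopropylsilyl)oxy]phenyl 2-(5-methoxy-2,2-dimethylchroman-6-yl)acetate F2. Treatment of F2 with DBU in the same flask should close the lactone by intramolecular Knoevenagel (Perkin-type) condensation, and the route is rejoined at 15.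

Step 8. Addition of the ylide to the phenoxide-deactivated, doubly ortho-substituted aldehyde may be sluggish, and the electron-rich vinylphenol may oligomerise through acid- or radical-induced pathways during isolation. The fallback sets out from 12 and 10 and never frees the vinylphenol. Steglich esterification of 12 with 10 (DIC, DMAP, CH2Cl2) should give 2-formyl-3-methoxy-5-[(triisopropylsilyl)oxy]phenyl 2-(5-methoxy-2,2-dimethylchroman-6-yl)acrylate F3. Takai–Lombardo methylenation (Zn, CH2Br2, TiCl4, THF, 0 °C), which is non-basic and leaves esters alone, should convert the formyl group into the vinyl group, and the route is rejoined at 14.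

Step 4. Oxidation or thallation of the electron-rich chroman ring, or α-methoxylation of the ketone, may compete with the aryl shift. The fallback sets out from 6 and keeps the carbon skeleton instead of rearranging it. Riley oxidation of the acetyl methyl group (SeO2, pyridine, 100 °C) should give 2-(5-methoxy-2,2-dimethylchroman-6-yl)-2-oxoacetic acid F4. Methylation (MeI, K2CO3, DMF) should give methyl 2-(5-methoxy-2,2-dimethylchroman-6-yl)-2-oxoacetate F5. Wittig methylenation of the keto group of F5 (Ph3PCH3Br, KOtBu, THF) should give the acrylate directly, and the route is rejoined at 9.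

**Further compounds**

F1 | step 10 | 2-(5-methoxy-2,2-dimethylchroman-6-yl)acetic acid | OC(=O)Cc1ccc2OC(C)(C)CCc2c1OC
F2 | step 10 | 2-formyl-3-methoxy-5-[(triisopropylsilyl)oxy]phenyl 2-(5-methoxy-2,2-dimethylchroman-6-yl)acetate | O=Cc1c(OC)cc(O[Si](C(C)C)(C(C)C)C(C)C)cc1OC(=O)Cc1ccc2OC(C)(C)CCc2c1OC
F3 | step 8 | 2-formyl-3-methoxy-5-[(triisopropylsilyl)oxy]phenyl 2-(5-methoxy-2,2-dimethylchroman-6-yl)acrylate | O=Cc1c(OC)cc(O[Si](C(C)C)(C(C)C)C(C)C)cc1OC(=O)C(=C)c1ccc2OC(C)(C)CCc2c1OC
F4 | step 4 | 2-(5-methoxy-2,2-dimethylchroman-6-yl)-2-oxoacetic acid | OC(=O)C(=O)c1ccc2OC(C)(C)CCc2c1OC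
F5 | step 4 | methyl 2-(5-methoxy-2,2-dimethylchroman-6-yl)-2-oxoacetate | COC(=O)C(=O)c1ccc2OC(C)(C)CCc2c1OC
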